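The numbers in the tables are calculated with constants of no real substance; noise was put on by code.

- The vessel is closed and stirred, and nobody reads its partner, so I judge it from target and substrate.

common to all: substrate 0.37 M

| charge | partner | remark | time |
|---|---|---|---|
| noon | 2 equiv | the very flask that is asked about, followed so far |  |
| autumn | 4 equiv | run made earlier |  |
| flask | 2.00 equiv |  | 6.0 d |

- noon (time / h: target / %, substrate / %): 6.00: 4.7, 6.2; 15.0: 7.2, 2.1; 40.0: 13.1, 2.2; 96.0: 12.7, 2.2
- autumn (time / h: target / %, substrate / %): 1.50: 6.5, 18.2; 4.00: 9.2, 4.0; 8.00: 10.5, 2.9; 12.0: 11.4, 2.0

(readings scatter by 1 percentage point)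

- beta: at 6.0 d add partner, 50.0% of the amount charged, then wait 12 d
- alpha: at 6.0 d take out 90% of the target then present, then wait 12 d
- gamma: change nothing and wait 12 d more
- eta: at 6.0 d add substrate, 50.0% of the amount charged, then wait 12 d

- removed target is counted in
- what was read earlier has a scatter of 1 percentage point, one standard deviation
- additions bring no volume worth counting

* target, in percent of the substrate first charged, at 6.0 d
* the option that brings most further target ("none" if no option brings more than 2 percentage points) (beta / alpha / gamma / eta / none)
* target present, with what was taken out counted in, in percent of the substrate first charged, after beta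
* target present, with what was taken out counted in, in percent of the substrate first charged, after gamma

- Time: noon target reads 13.1% at 40.0 h and 12.7% at 96.0 h, inside the scatter of 1 percentage point. So I take 12.9% for this flask at 6.0 d, and I expect gamma to stay under 2 points.
- Partner: noon target stalls with 84.9% of the substrate in unread forms. Autumn, with 4 equiv, reads 9.2% at 4.00 h, but noon reads 7.2% at 15.0 h. So I bet that the stall lies with partner.
- I give the first equivalent to the substrate and call the rest spare. Noon has one spare equivalent, and it turned 13.2% of the reacted material into target; this share is my spare-equivalent conversion.
- Beta adds 1.00 equiv. My first answer repeats the 12.9%. Going round once more, the dose meets the remaining 84.9%, so it gains 11 points and reaches 23.9%.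
- Alpha takes out target and adds no partner, so under my bet it gains under 2 points.
- Eta adds material, but unread material already stands at 84.9%, so under my bet it also gains under 2 points. I choose beta.
- The forecast gives 13%, 13% after gamma and 13.3% after beta, and it chooses eta: “Waiting or adding partner should therefore gain little”. We part on beta and on the choice.
- The flask gives 13.1%, then 13.2% after gamma and 26.7% after beta. The gains are 14 points for beta, 0.031 points for alpha, 0.031 points for gamma and 0.013 points for eta, so the best is beta.

    substrate ⇌ intermediate A (K = 0.680, k = 6.60 × 10⁻⁴ /min)
    substrate ⇌ intermediate B (K = 15.0, k = 0.00350 /min)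
    substrate + partner → intermediate C (k = 0.0220 /M/min)
    partner + intermediate C ⇌ intermediate D (K = 0.710 /M, k = 0.00430 /M/min)
    partner + intermediate C → target (k = 0.00200 /M/min)
    partner → decomposed reagent (k = 1.40 × 10⁻⁴ /min)
    2 partner → homo dimer (k = 0.00890 /M/min)

- At 144 h this flask's partner, the limiting reagent, stands at 0.0246% of its charge, and its homo dimer holds 0.428 M of partner, more than the 0.0486 M of target. A neighbour flask, charged with 3.40 equiv of partner, should reach 28.2% by my conversion, but it gives 19.0%, with 70.0% of its charged partner in homo dimer.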